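**Plan**

1. Disconnections: the seven phenols are carried as methyl ethers and freed last. In the upper, styryl-bearing 2,3-dihydrobenzofuran the bonds C3–C5' (to the lower unit), C2–C3 and O1–C2 are cut; in the lower ring the matching C3'–aryl, C2'–C3' and O1'–C2' bonds are cut.
2. Enabling feature: each five-membered ring O1–C2–C3–C3a–C7a consists of a phenolic carbon C7a, its ortho carbon C3a bearing a diarylmethine C3, and an O-benzylic C2 with a 4-oxyphenyl group. That is an o-quinone methide (C7a=O, C3a=C3) plus a one-carbon 4-methoxybenzyl sulfonium ylide. Ring B (the catechol-type arene) is the fused arene of the lower ring and, through C5', the C3 aryl of the upper ring.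
3. Forward order: the lower ring is closed first from an aryl Grignard reagent, O-Boc 5-bromo-o-vanillin and the ylide. Bromine–lithium exchange at C5', addition to the O-Boc stilbene salicylaldehyde and closure of the upper ring follow in one flask, then sevenfold O-demethylation.
4. Stereochemistry: the two enantiomeric C2-symmetric 2,5-dimethylthiolanium ylides (from the two hexane-2,5-diols) set C2' (R) and C2 (S). Trans-selective annulation sets C3' (R) and C3 (S). The E-alkene is bought with the stilbene.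

Key step: step 13

Assumption: the thiolanium benzylides are taken to show toward an o-quinone methide the facial sense they show toward aldehydes, which assigns the (2R,5R) salt to the (2R,3R) ring and the (2S,5S) salt to the (2S,3S) ring; this is to be checked on a model o-quinone methide, and the two salts change places if the sense proves opposite.

Locants follow 1-benzofuran numbering; primed locants belong to the lower unit. Shorthand used in names: DBF = (2R,3R)-3-(3,5-dimethoxyphenyl)-7-methoxy-2-(4-methoxyphenyl)-2,3-dihydro-1-benzofuran-5-yl.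

**Route**

Step 1
Reactants: 1 5-bromo-2-hydroxy-3-methoxybenzaldehyde
Product: 2 tert-butyl 4-bromo-2-formyl-6-methoxyphenyl carbonate
Conditions: Boc2O (1.1 equiv), i-Pr2NEt, DMAP (cat.), THF, 0 °C to rt
Reagents that add atoms: di-tert-butyl dicarbonate, CC(C)(C)OC(=O)OC(=O)OC(C)(C)C
Why: DMAP-catalysed O-acylation of the phenol with Boc2O is the standard entry to O-Boc salicylaldehydes and leaves the aldehyde and the aryl bromide untouched.

Step 2
Reactants: 3 1-bromo-3,5-dimethoxybenzene
Product: 4 (3,5-dimethoxyphenyl)magnesium bromide (THF solution, titrated and used as such)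
Conditions: Mg turnings, 1,2-dibromoethane (cat.), THF, 40 °C then rt
Reagents that add atoms: magnesium, [Mg]
Why: Grignard reagent formation by insertion of magnesium into the aryl C–Br bond, to which the two methoxy groups are inert.

Step 3
Reactants: 5 (2S,5S)-hexane-2,5-diol
Product: 6 (2S,5S)-hexane-2,5-diyl dimethanesulfonate
Conditions: MsCl, Et3N, CH2Cl2, −20 to 0 °C
Reagents that add atoms: methanesulfonyl chloride, CS(=O)(=O)Cl
Why: Mesylation of the two secondary alcohols breaks only O–H bonds, so both centres keep the S configuration.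

Step 4
Reactants: 6 (2S,5S)-hexane-2,5-diyl dimethanesulfonate
Product: 7 (2R,5R)-2,5-dimethylthiolane
Conditions: Na2S·9H2O, DMSO, rt; distillation
Reagents that add atoms: sodium sulfide nonahydrate (Na2S·9H2O), [Na+].[Na+].[S-2]
Why: Twofold SN2 displacement by sulfide (intermolecular, then 5-exo-tet) inverts both carbons and should give the C2-symmetric (2R,5R)-thiolane.

Step 5
Reactants: 7 (2R,5R)-2,5-dimethylthiolane; 8 4-methoxybenzyl alcohol
Product: 9 (2R,5R)-1-(4-methoxybenzyl)-2,5-dimethylthiolan-1-ium tetrafluoroborate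
Conditions: HBF4·OEt2, CH2Cl2, 0 °C to rt (8 added slowly to 7 and the acid); precipitation with Et2O
Reagents that add atoms: tetrafluoroboric acid (HBF4, as diethyl ether complex; supplies the counter-ion), [H+].F[B-](F)(F)F
Why: Acid-promoted S-alkylation of a sulfide by a benzylic alcohol: HBF4 ionises the alcohol to the 4-methoxybenzyl cation, which the sulfide traps, and because the two lone pairs of the C2-symmetric thiolane are equivalent, sulfur does not become a stereocentre.

Step 6
Reactants: 2 tert-butyl 4-bromo-2-formyl-6-methoxyphenyl carbonate; 4 (3,5-dimethoxyphenyl)magnesium bromide; 9 (2R,5R)-1-(4-methoxybenzyl)-2,5-dimethylthiolan-1-ium tetrafluoroborate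
Product: 15 (2R,3R)-5-bromo-3-(3,5-dimethoxyphenyl)-7-methoxy-2-(4-methoxyphenyl)-2,3-dihydro-1-benzofuran, via magnesium alkoxide 10 (not isolated), via phenoxide carbonate 11 (not isolated), via o-quinone methide 12 (not isolated), via sulfonium ylide 13 (not isolated), via betaine 14 (not isolated)
Conditions: 2, THF, −78 °C, 4 (1.0 equiv); then 13 [from 9 (1.2 equiv), LiN(SiMe3)2, THF–CH2Cl2, −78 °C] by cannula; −78 to 0 °C
Reagents that add atoms: none
Why: Proposed new method: the aryl Grignard reagent adds to the aldehyde, alkoxide 10 pulls the Boc group off the neighbouring phenol oxygen (11), warming expels tert-butyl carbonate to release o-quinone methide 12, the carbanion carbon of ylide 13 attacks its methide carbon to give the rearomatised betaine 14, and the phenoxide displaces the thiolane in a 5-exo-tet SN2 step with inversion, so that C2 (R) is fixed by the open face of the C2-symmetric ylide and C3 (R) by the trans-selective addition and closure; the closest known reaction types are o-quinone methide generation from O-Boc salicylaldehydes with organometallic reagents, the [4+1] annulation of o-quinone methides with sulfonium ylides to trans-2,3-dihydrobenzofurans, and aldehyde epoxidation with C2-symmetric thiolanium benzylides.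

Step 7
Reactants: 16 (E)-3,5,4'-trimethoxystilbene
Product: 17 2,4-dimethoxy-6-[(E)-2-(4-methoxyphenyl)ethenyl]benzaldehyde
Conditions: POCl3, DMF, 0 to 70 °C; then H2O
Reagents that add atoms: N,N-dimethylformamide (formyl carbon), CN(C)C=O; water (formyl oxygen), O
Why: Vilsmeier–Haack formylation, in which the chloroiminium ion should attack C2 of the dimethoxy ring (para to one methoxy group, ortho to the other, less crowded than C4 between the two methoxy groups) while the E-alkene stays as it is.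

Step 8
Reactants: 17 2,4-dimethoxy-6-[(E)-2-(4-methoxyphenyl)ethenyl]benzaldehyde
Product: 18 2-hydroxy-4-methoxy-6-[(E)-2-(4-methoxyphenyl)ethenyl]benzaldehyde
Conditions: BCl3 (1.2 equiv), CH2Cl2, −78 to 0 °C; then H2O
Reagents that add atoms: none
Why: Chelation-directed ether cleavage, in which BCl3 bound between the aldehyde oxygen and the ortho methoxy oxygen delivers chloride to that methyl group only and leaves the other two methyl ethers and the alkene.

Step 9
Reactants: 18 2-hydroxy-4-methoxy-6-[(E)-2-(4-methoxyphenyl)ethenyl]benzaldehyde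
Product: 19 tert-butyl 2-formyl-5-methoxy-3-[(E)-2-(4-methoxyphenyl)ethenyl]phenyl carbonate
Conditions: Boc2O (1.2 equiv), i-Pr2NEt, DMAP (cat.), THF, 0 °C to rt
Reagents that add atoms: di-tert-butyl dicarbonate, CC(C)(C)OC(=O)OC(=O)OC(C)(C)C
Why: DMAP-catalysed O-acylation of the hydrogen-bonded phenol with Boc2O, as in step 1, with aldehyde and stilbene as spectators.

Step 10
Reactants: 20 (2R,5R)-hexane-2,5-diol
Product: 21 (2R,5R)-hexane-2,5-diyl dimethanesulfonate
Conditions: MsCl, Et3N, CH2Cl2, −20 to 0 °C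
Reagents that add atoms: methanesulfonyl chloride, CS(=O)(=O)Cl
Why: Mesylation with retention at both carbons, the mirror image of step 3.

Step 11
Reactants: 21 (2R,5R)-hexane-2,5-diyl dimethanesulfonate
Product: 22 (2S,5S)-2,5-dimethylthiolane
Conditions: Na2S·9H2O, DMSO, rt; distillation
Reagents that add atoms: sodium sulfide nonahydrate (Na2S·9H2O), [Na+].[Na+].[S-2]
Why: Double SN2 displacement by sulfide with inversion at both carbons, the mirror image of step 4.

Step 12
Reactants: 22 (2S,5S)-2,5-dimethylthiolane; 8 4-methoxybenzyl alcohol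
Product: 23 (2S,5S)-1-(4-methoxybenzyl)-2,5-dimethylthiolan-1-ium tetrafluoroborate
Conditions: HBF4·OEt2, CH2Cl2, 0 °C to rt; precipitation with Et2O
Reagents that add atoms: tetrafluoroboric acid (HBF4, as diethyl ether complex; supplies the counter-ion), [H+].F[B-](F)(F)F
Why: Acid-promoted S-alkylation through the 4-methoxybenzyl cation, as in step 5, giving the enantiomeric salt without a sulfur stereocentre.

Step 13
Reactants: 15 (2R,3R)-5-bromo-3-(3,5-dimethoxyphenyl)-7-methoxy-2-(4-methoxyphenyl)-2,3-dihydro-1-benzofuran; 19 tert-butyl 2-formyl-5-methoxy-3-[(E)-2-(4-methoxyphenyl)ethenyl]phenyl carbonate; 23 (2S,5S)-1-(4-methoxybenzyl)-2,5-dimethylthiolan-1-ium tetrafluoroborate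
Product: 30 (2S,3S)-3-DBF-6-methoxy-2-(4-methoxyphenyl)-4-[(E)-2-(4-methoxyphenyl)ethenyl]-2,3-dihydro-1-benzofuran (heptamethyl ether of the target), via aryllithium 24 (not isolated), via lithium alkoxide 25 (not isolated), via phenoxide carbonate 26 (not isolated), via o-quinone methide 27 (not isolated), via sulfonium ylide 28 (not isolated), via betaine 29 (not isolated)
Conditions: 15, t-BuLi (2.0 equiv), THF, −78 °C; 19 (1.0 equiv), −78 °C; then 28 [from 23 (1.3 equiv), LiN(SiMe3)2, THF–CH2Cl2, −78 °C] by cannula, then MgBr2·OEt2; −78 to −20 °C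
Reagents that add atoms: none
Why: Proposed new method: bromine–lithium exchange gives aryllithium 24, which adds to the aldehyde of 19; alkoxide 25 takes over the Boc group to give phenoxide 26, and MgBr2 then promotes loss of tert-butyl carbonate to o-quinone methide 27, a vinylogous ester through its ring methoxy group. Ylide 28, already present when 27 is released, adds through carbon to the methide carbon to give betaine 29, and the phenoxide closes the upper dihydrofuran ring by 5-exo-tet SN2 displacement of the thiolane (O1–C2) after the C5'–C3 and C3–C2 bonds have formed in the same flask. The closest known reaction types are o-quinone methide generation from O-Boc salicylaldehydes with organolithium reagents and magnesium salts, the [4+1] annulation of o-quinone methides with sulfonium ylides to trans-2,3-dihydrobenzofurans, and asymmetric epoxidation with C2-symmetric thiolanium benzylides. C2 (S) is controlled by the (2S,5S)-thiolane, whose methyl group cis to the ylide carbon blocks one face, followed by inversion in the closure; C3 (S) is controlled relative to C2 by the trans-selective addition and closure that keeps the two aryl groups apart, and since the centres of the lower ring are remote the step should be reagent-controlled. The step needs chemoselectivity (only the ylide may add to 27, secured by exactly one equivalent of aryllithium that the aldehyde consumes at −78 °C before 27 is set free) and must avoid a benzylic cation, which the ortho E-styryl group would trap to an indane; the wholly anionic course secures this.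

Step 14
Reactants: 30 (2S,3S)-3-DBF-6-methoxy-2-(4-methoxyphenyl)-4-[(E)-2-(4-methoxyphenyl)ethenyl]-2,3-dihydro-1-benzofuran
Product: 31 (2S,3S)-3-[(2R,3R)-3-(3,5-dihydroxyphenyl)-7-hydroxy-2-(4-hydroxyphenyl)-2,3-dihydro-1-benzofuran-5-yl]-2-(4-hydroxyphenyl)-4-[(E)-2-(4-hydroxyphenyl)ethenyl]-2,3-dihydro-1-benzofuran-6-ol (CNP0172909.1)
Conditions: BCl3 (excess), n-Bu4NI (excess), CH2Cl2, −78 to 0 °C; then H2O
Reagents that add atoms: none
Why: Lewis acid-assisted nucleophilic ether cleavage (BCl3 activates each ArO–Me bond and iodide removes the methyl group by SN2) runs at low temperature, which should spare the two benzylic C2–O bonds, the E-alkene and all four stereocentres.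

**Compound list**

1 | 5-bromo-2-hydroxy-3-methoxybenzaldehyde | COc1cc(Br)cc(C=O)c1O | starting material
2 | tert-butyl 4-bromo-2-formyl-6-methoxyphenyl carbonate | COc1cc(Br)cc(C=O)c1OC(=O)OC(C)(C)C | intermediate
3 | 1-bromo-3,5-dimethoxybenzene | COc1cc(Br)cc(OC)c1 | starting material
4 | (3,5-dimethoxyphenyl)magnesium bromide | COc1cc(OC)cc([Mg]Br)c1 | intermediate
5 | (2S,5S)-hexane-2,5-diol | C[C@H](O)CC[C@H](C)O | starting material
6 | (2S,5S)-hexane-2,5-diyl dimethanesulfonate | C[C@H](OS(C)(=O)=O)CC[C@H](C)OS(C)(=O)=O | intermediate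
7 | (2R,5R)-2,5-dimethylthiolane | C[C@@H]1CC[C@@H](C)S1 | intermediate
8 | 4-methoxybenzyl alcohol | COc1ccc(CO)cc1 | starting material
9 | (2R,5R)-1-(4-methoxybenzyl)-2,5-dimethylthiolan-1-ium tetrafluoroborate | C[C@@H]1CC[C@@H](C)[S+]1Cc1ccc(OC)cc1.F[B-](F)(F)F | intermediate
10 | bromomagnesium {5-bromo-2-[(tert-butoxycarbonyl)oxy]-3-methoxyphenyl}(3,5-dimethoxyphenyl)methanolate (carbinol carbon not controlled) | COc1cc(Br)cc(C(O[Mg]Br)c2cc(OC)cc(OC)c2)c1OC(=O)OC(C)(C)C | intermediate
11 | bromomagnesium 4-bromo-2-{[(tert-butoxycarbonyl)oxy](3,5-dimethoxyphenyl)methyl}-6-methoxyphenolate | COc1cc(Br)cc(C(OC(=O)OC(C)(C)C)c2cc(OC)cc(OC)c2)c1O[Mg]Br | intermediate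
12 | (6E)-4-bromo-6-(3,5-dimethoxybenzylidene)-2-methoxycyclohexa-2,4-dien-1-one | O=C1C(OC)=CC(Br)=C/C1=C\c1cc(OC)cc(OC)c1 | intermediate
13 | [(2R,5R)-2,5-dimethylthiolan-1-ium-1-yl](4-methoxyphenyl)methanide | C[C@@H]1CC[C@@H](C)[S+]1[CH-]c1ccc(OC)cc1 | intermediate
14 | 4-bromo-2-[(1R,2S)-1-(3,5-dimethoxyphenyl)-2-[(2R,5R)-2,5-dimethylthiolan-1-ium-1-yl]-2-(4-methoxyphenyl)ethyl]-6-methoxyphenolate | [O-]c1c(OC)cc(Br)cc1[C@@H](c1cc(OC)cc(OC)c1)[C@@H](c1ccc(OC)cc1)[S+]1[C@H](C)CC[C@H]1C | intermediate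
15 | (2R,3R)-5-bromo-3-(3,5-dimethoxyphenyl)-7-methoxy-2-(4-methoxyphenyl)-2,3-dihydro-1-benzofuran (trans) | Brc1cc(OC)c2c(c1)[C@@H](c1cc(OC)cc(OC)c1)[C@H](c1ccc(OC)cc1)O2 | intermediate
16 | (E)-3,5,4'-trimethoxystilbene | COc1ccc(/C=C/c2cc(OC)cc(OC)c2)cc1 | starting material
17 | 2,4-dimethoxy-6-[(E)-2-(4-methoxyphenyl)ethenyl]benzaldehyde | COc1ccc(/C=C/c2cc(OC)cc(OC)c2C=O)cc1 | intermediate
18 | 2-hydroxy-4-methoxy-6-[(E)-2-(4-methoxyphenyl)ethenyl]benzaldehyde | COc1ccc(/C=C/c2cc(OC)cc(O)c2C=O)cc1 | intermediate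
19 | tert-butyl 2-formyl-5-methoxy-3-[(E)-2-(4-methoxyphenyl)ethenyl]phenyl carbonate | COc1ccc(/C=C/c2cc(OC)cc(OC(=O)OC(C)(C)C)c2C=O)cc1 | intermediate
20 | (2R,5R)-hexane-2,5-diol | C[C@@H](O)CC[C@@H](C)O | starting material
21 | (2R,5R)-hexane-2,5-diyl dimethanesulfonate | C[C@@H](OS(C)(=O)=O)CC[C@@H](C)OS(C)(=O)=O | intermediate
22 | (2S,5S)-2,5-dimethylthiolane | C[C@H]1CC[C@H](C)S1 | intermediate
23 | (2S,5S)-1-(4-methoxybenzyl)-2,5-dimethylthiolan-1-ium tetrafluoroborate | C[C@H]1CC[C@H](C)[S+]1Cc1ccc(OC)cc1.F[B-](F)(F)F | intermediate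
24 | DBF-lithium, [(2R,3R)-3-(3,5-dimethoxyphenyl)-7-methoxy-2-(4-methoxyphenyl)-2,3-dihydro-1-benzofuran-5-yl]lithium | [Li]c1cc(OC)c2c(c1)[C@@H](c1cc(OC)cc(OC)c1)[C@H](c1ccc(OC)cc1)O2 | intermediate
25 | lithium (DBF){2-[(tert-butoxycarbonyl)oxy]-4-methoxy-6-[(E)-2-(4-methoxyphenyl)ethenyl]phenyl}methanolate (carbinol carbon not controlled) | COc1ccc(/C=C/c2cc(OC)cc(OC(=O)OC(C)(C)C)c2C(O[Li])c2cc(OC)c3c(c2)[C@@H](c2cc(OC)cc(OC)c2)[C@H](c2ccc(OC)cc2)O3)cc1 | intermediate
26 | lithium 2-{[(tert-butoxycarbonyl)oxy](DBF)methyl}-5-methoxy-3-[(E)-2-(4-methoxyphenyl)ethenyl]phenolate | COc1ccc(/C=C/c2cc(OC)cc(O[Li])c2C(OC(=O)OC(C)(C)C)c2cc(OC)c3c(c2)[C@@H](c2cc(OC)cc(OC)c2)[C@H](c2ccc(OC)cc2)O3)cc1 | intermediate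
27 | 6-[(DBF)methylidene]-3-methoxy-5-[(E)-2-(4-methoxyphenyl)ethenyl]cyclohexa-2,4-dien-1-one (exocyclic geometry not assigned) | COc1ccc(/C=C/C2=CC(OC)=CC(=O)C2=Cc2cc(OC)c3c(c2)[C@@H](c2cc(OC)cc(OC)c2)[C@H](c2ccc(OC)cc2)O3)cc1 | intermediate
28 | [(2S,5S)-2,5-dimethylthiolan-1-ium-1-yl](4-methoxyphenyl)methanide | C[C@H]1CC[C@H](C)[S+]1[CH-]c1ccc(OC)cc1 | intermediate
29 | 2-{(1S,2R)-1-(DBF)-2-[(2S,5S)-2,5-dimethylthiolan-1-ium-1-yl]-2-(4-methoxyphenyl)ethyl}-5-methoxy-3-[(E)-2-(4-methoxyphenyl)ethenyl]phenolate | COc1ccc(/C=C/c2cc(OC)cc([O-])c2[C@H](c2cc(OC)c3c(c2)[C@@H](c2cc(OC)cc(OC)c2)[C@H](c2ccc(OC)cc2)O3)[C@H](c2ccc(OC)cc2)[S+]2[C@@H](C)CC[C@@H]2C)cc1 | intermediate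
30 | (2S,3S)-3-(DBF)-6-methoxy-2-(4-methoxyphenyl)-4-[(E)-2-(4-methoxyphenyl)ethenyl]-2,3-dihydro-1-benzofuran (heptamethyl ether of the target) | COc1ccc(/C=C/c2cc(OC)cc3c2[C@H](c2cc(OC)c4c(c2)[C@@H](c2cc(OC)cc(OC)c2)[C@H](c2ccc(OC)cc2)O4)[C@@H](c2ccc(OC)cc2)O3)cc1 | intermediate
31 | (2S,3S)-3-[(2R,3R)-3-(3,5-dihydroxyphenyl)-7-hydroxy-2-(4-hydroxyphenyl)-2,3-dihydro-1-benzofuran-5-yl]-2-(4-hydroxyphenyl)-4-[(E)-2-(4-hydroxyphenyl)ethenyl]-2,3-dihydro-1-benzofuran-6-ol (CNP0172909.1) | Oc1ccc(/C=C/c2cc(O)cc3c2[C@H](c2cc(O)c4c(c2)[C@@H](c2cc(O)cc(O)c2)[C@H](c2ccc(O)cc2)O4)[C@@H](c2ccc(O)cc2)O3)cc1 | target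

**Step count and risks**

Total: 14 steps. Longest linear sequence: 6 steps (steps 3, 4, 5, 6, 13, 14, from (2S,5S)-hexane-2,5-diol).

Steps most likely to fail:

1. Step 13 (proposed method). The o-quinone methide may be consumed by dimerisation or by its own phenoxide precursor faster than by the short-lived ylide. The ylide may rearrange before the o-quinone methide is released. Facial and trans selectivity may be poor at a methide carbon flanked by the styryl group.

   Fallback, from 15 and 3 back to 30, by known chemistry: catalyst-controlled carbene C–H insertion with the alkene installed last. Vilsmeier–Haack formylation of 3 (POCl3, DMF) should give 2-bromo-4,6-dimethoxybenzaldehyde F1. Chelation-directed demethylation (BCl3, CH2Cl2, −78 to 0 °C) should give 2-bromo-6-hydroxy-4-methoxybenzaldehyde F2. O-alkylation with 4-methoxybenzyl chloride (K2CO3, DMF) should give 2-bromo-4-methoxy-6-[(4-methoxybenzyl)oxy]benzaldehyde F3. Aryllithium 24 (from 15, t-BuLi, THF, −78 °C) would add to F3 to give the carbinol (DBF){2-bromo-4-methoxy-6-[(4-methoxybenzyl)oxy]phenyl}methanol F4. Dess–Martin oxidation would give the ketone (DBF){2-bromo-4-methoxy-6-[(4-methoxybenzyl)oxy]phenyl}methanone F5. Condensation with hydrazine (N2H4·H2O, AcOH cat., EtOH, reflux, forcing if needed) would give the hydrazone of F5, F6. Oxidation with MnO2 would give the diaryldiazomethane [(DBF)(diazo)methyl]-2-bromo-4-methoxy-6-[(4-methoxybenzyl)oxy]benzene F7. With Rh2(PTAD)4 (dirhodium tetrakis[(1-adamantyl)(N-phthalimido)acetate], the ligand enantiomer that delivers 3S), the donor/donor carbene should insert into the O-benzylic C–H bond and give the cis compound (2R,3S)-4-bromo-3-(DBF)-6-methoxy-2-(4-methoxyphenyl)-2,3-dihydro-1-benzofuran F8. CF3CO2H in CH2Cl2 should epimerise C2 through reversible C2–O ionisation to the trans isomer (2S,3S)-4-bromo-3-(DBF)-6-methoxy-2-(4-methoxyphenyl)-2,3-dihydro-1-benzofuran F9; this is safe here because no alkene is present yet. A Mizoroki–Heck reaction of F9 with 4-methoxystyrene (Pd(OAc)2, P(o-tol)3, Et3N, DMF, 100 °C) would return to 30.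

2. Step 6 (proposed method). The same processes threaten it: over-addition of the Grignard reagent to the o-quinone methide, decay of the ylide before the o-quinone methide forms, and erosion of trans or facial selectivity.

   Fallback, from 1 and 4 back to 15, by known chemistry. O-alkylation of 1 with 4-methoxybenzyl chloride (K2CO3, DMF) should give 5-bromo-3-methoxy-2-[(4-methoxybenzyl)oxy]benzaldehyde F10. Addition of 4 would give {5-bromo-3-methoxy-2-[(4-methoxybenzyl)oxy]phenyl}(3,5-dimethoxyphenyl)methanol F11. Dess–Martin oxidation would give the benzophenone {5-bromo-3-methoxy-2-[(4-methoxybenzyl)oxy]phenyl}(3,5-dimethoxyphenyl)methanone F12. Hydrazine would give its hydrazone F13. MnO2 would give the diazo compound 5-bromo-1-[diazo(3,5-dimethoxyphenyl)methyl]-3-methoxy-2-[(4-methoxybenzyl)oxy]benzene F14. With Rh2(PTAD)4 (the ligand enantiomer that delivers 3R), intramolecular carbene insertion into the O-benzylic C–H bond should give cis-(2S,3R)-5-bromo-3-(3,5-dimethoxyphenyl)-7-methoxy-2-(4-methoxyphenyl)-2,3-dihydro-1-benzofuran F15. Acid-mediated epimerisation at C2 (CF3CO2H, CH2Cl2) would return to trans 15.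

3. Step 14. Lewis acid ionisation of the benzylic C2–O bonds (ring opening, epimerisation), cationic cyclisation onto the stilbene, or incomplete cleavage of the seven ethers may occur.

   Fallback, from 30 back to 31: basic nucleophilic ether cleavage with NaSEt in DMF at 130–150 °C (SN2 at the methyl groups), a medium in which neither a benzylic cation nor a protonated stilbene can arise. The crude heptaphenol would be peracetylated (Ac2O, pyridine) to the heptaacetate of the target F16 for chromatographic purification. Mild methanolysis (K2CO3, MeOH, 0 °C) would then return to 31.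

Further compounds

F1 | step 13 | 2-bromo-4,6-dimethoxybenzaldehyde | COc1cc(Br)c(C=O)c(OC)c1
F2 | step 13 | 2-bromo-6-hydroxy-4-methoxybenzaldehyde | COc1cc(O)c(C=O)c(Br)c1
F3 | step 13 | 2-bromo-4-methoxy-6-[(4-methoxybenzyl)oxy]benzaldehyde | COc1ccc(COc2cc(OC)cc(Br)c2C=O)cc1
F4 | step 13 | (DBF){2-bromo-4-methoxy-6-[(4-methoxybenzyl)oxy]phenyl}methanol | COc1ccc(COc2cc(OC)cc(Br)c2C(O)c2cc(OC)c3c(c2)[C@@H](c2cc(OC)cc(OC)c2)[C@H](c2ccc(OC)cc2)O3)cc1
F5 | step 13 | (DBF){2-bromo-4-methoxy-6-[(4-methoxybenzyl)oxy]phenyl}methanone | COc1ccc(COc2cc(OC)cc(Br)c2C(=O)c2cc(OC)c3c(c2)[C@@H](c2cc(OC)cc(OC)c2)[C@H](c2ccc(OC)cc2)O3)cc1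
F6 | step 13 | hydrazone of (DBF){2-bromo-4-methoxy-6-[(4-methoxybenzyl)oxy]phenyl}methanone | COc1ccc(COc2cc(OC)cc(Br)c2C(=NN)c2cc(OC)c3c(c2)[C@@H](c2cc(OC)cc(OC)c2)[C@H](c2ccc(OC)cc2)O3)cc1
F7 | step 13 | [(DBF)(diazo)methyl]-2-bromo-4-methoxy-6-[(4-methoxybenzyl)oxy]benzene | COc1ccc(COc2cc(OC)cc(Br)c2C(=[N+]=[N-])c2cc(OC)c3c(c2)[C@@H](c2cc(OC)cc(OC)c2)[C@H](c2ccc(OC)cc2)O3)cc1
F8 | step 13 | (2R,3S)-4-bromo-3-(DBF)-6-methoxy-2-(4-methoxyphenyl)-2,3-dihydro-1-benzofuran (cis) | Brc1cc(OC)cc2c1[C@H](c1cc(OC)c3c(c1)[C@@H](c1cc(OC)cc(OC)c1)[C@H](c1ccc(OC)cc1)O3)[C@H](c1ccc(OC)cc1)O2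
F9 | step 13 | (2S,3S)-4-bromo-3-(DBF)-6-methoxy-2-(4-methoxyphenyl)-2,3-dihydro-1-benzofuran (trans) | Brc1cc(OC)cc2c1[C@H](c1cc(OC)c3c(c1)[C@@H](c1cc(OC)cc(OC)c1)[C@H](c1ccc(OC)cc1)O3)[C@@H](c1ccc(OC)cc1)O2
F10 | step 6 | 5-bromo-3-methoxy-2-[(4-methoxybenzyl)oxy]benzaldehyde | COc1ccc(COc2c(OC)cc(Br)cc2C=O)cc1
F11 | step 6 | {5-bromo-3-methoxy-2-[(4-methoxybenzyl)oxy]phenyl}(3,5-dimethoxyphenyl)methanol | COc1ccc(COc2c(OC)cc(Br)cc2C(O)c2cc(OC)cc(OC)c2)cc1
F12 | step 6 | {5-bromo-3-methoxy-2-[(4-methoxybenzyl)oxy]phenyl}(3,5-dimethoxyphenyl)methanone | COc1ccc(COc2c(OC)cc(Br)cc2C(=O)c2cc(OC)cc(OC)c2)cc1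
F13 | step 6 | hydrazone of {5-bromo-3-methoxy-2-[(4-methoxybenzyl)oxy]phenyl}(3,5-dimethoxyphenyl)methanone | COc1ccc(COc2c(OC)cc(Br)cc2C(=NN)c2cc(OC)cc(OC)c2)cc1
F14 | step 6 | 5-bromo-1-[diazo(3,5-dimethoxyphenyl)methyl]-3-methoxy-2-[(4-methoxybenzyl)oxy]benzene | COc1ccc(COc2c(OC)cc(Br)cc2C(=[N+]=[N-])c2cc(OC)cc(OC)c2)cc1
F15 | step 6 | (2S,3R)-5-bromo-3-(3,5-dimethoxyphenyl)-7-methoxy-2-(4-methoxyphenyl)-2,3-dihydro-1-benzofuran (cis) | Brc1cc(OC)c2c(c1)[C@@H](c1cc(OC)cc(OC)c1)[C@@H](c1ccc(OC)cc1)O2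
F16 | step 14 | heptaacetate of the target (all seven phenols as acetates) | CC(=O)Oc1ccc(/C=C/c2cc(OC(C)=O)cc3c2[C@H](c2cc(OC(C)=O)c4c(c2)[C@@H](c2cc(OC(C)=O)cc(OC(C)=O)c2)[C@H](c2ccc(OC(C)=O)cc2)O4)[C@@H](c2ccc(OC(C)=O)cc2)O3)cc1
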